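**Plan**
- Retrosynthetic cuts, in order: the fifteen O‑benzyl groups; the aryl ether bond O1–C8a of the lower all‑cis flavan unit, which opens it to a 1,2,3‑trioxygenated 1,3‑diarylpropane carrying fluorine at the future C8a; the C4(middle unit)–O ether bond; the C4(upper unit)–C8(middle unit) bond; and, in the open chain, the aryl–carbonyl bond C4a–C4 and the aldol bond C2–C3.
- Forward: (−)‑epicatechin is perbenzylated and converted into a 4β‑alkoxy donor and a 4β‑benzylthio acceptor, which are joined to the upper–middle dimer thioether. The open chain is built by glycolate aldol reaction, Weinreb ketone synthesis with a lithiated fluoro‑bis(benzyloxy)benzene and chelation‑controlled reduction. Silver‑promoted etherification joins the halves, then desilylation, closure of the last pyran ring and hydrogenolysis.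
- Stereochemistry: the upper and middle units keep C2/C3 of (−)‑epicatechin, and their C4 centres arise by attack trans to O3. In the lower unit C2/C3 come from an Evans syn aldol with the (R)‑auxiliary and C4 from a Cram‑chelate reduction; the ring closure breaks no bond at a stereocentre.
- Enabling feature: in the open‑chain precursor the C–F carbon of ring A (future C8a) is ortho to the C4 substituent and five atoms from the C2 oxygen, so O1 can close a six‑membered ring by displacing fluoride. The 5‑ and 7‑benzyloxy groups are meta to that carbon and act on it only inductively.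

Key step: step 15

Remark: unit A is the upper flavan (C4 bonded to C8 of unit B), unit B the middle one, unit C the ether‑linked lower one (2S series, 2,3‑cis‑3,4‑cis); "4β" in units A and B means trans to the 3‑oxygen; Bn = benzyl, TBS = tert‑butyldimethylsilyl.

**Step 1**
Reactants: 1 (−)‑epicatechin
Product: 2 5,7,3′,4′‑tetra‑O‑benzyl‑(−)‑epicatechin
Conditions: BnBr (4.4 equiv), K2CO3, DMF, 0 °C → rt
Reagents that add atoms: benzyl bromide, BrCc1ccccc1
Why: Williamson etherification in which K2CO3 deprotonates only the four phenols, so the secondary 3‑OH stays free and the 2R,3R centres of the natural product are untouched.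

**Step 2**
Reactants: 2 5,7,3′,4′‑tetra‑O‑benzyl‑(−)‑epicatechin
Product: 4 3,5,7,3′,4′‑penta‑O‑benzyl‑(−)‑epicatechin, via sodium alkoxide 3 (not isolated)
Conditions: NaH, DMF, 0 °C; then BnBr, Bu4NI (cat.), 0 °C → rt
Reagents that add atoms: benzyl bromide, BrCc1ccccc1
Why: Williamson etherification of the secondary alkoxide caps O3, which would otherwise compete as an O‑nucleophile in the cation steps and as an alkoxide in the ring closure.

**Step 3**
Reactants: 4 3,5,7,3′,4′‑penta‑O‑benzyl‑(−)‑epicatechin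
Product: 5 4β‑(2‑ethoxyethoxy)‑3,5,7,3′,4′‑penta‑O‑benzyl‑(−)‑epicatechin (2,3‑cis, 3,4‑trans)
Conditions: DDQ (2 equiv), 2‑ethoxyethanol (5 equiv), CH2Cl2, rt
Reagents that add atoms: 2‑ethoxyethanol, CCOCCO
Why: Oxidative benzylic C–H alkoxylation in which DDQ removes hydride from C4 (cation stabilised by O1, O5 and O7 of ring A) and the alcohol should add trans to the 3‑benzyloxy group, as is usual in the 2,3‑cis series.

**Step 4**
Reactants: 5 4β‑(2‑ethoxyethoxy)‑penta‑O‑benzylepicatechin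
Product: 6 4β‑(benzylthio)‑3,5,7,3′,4′‑penta‑O‑benzyl‑(−)‑epicatechin (2,3‑cis, 3,4‑trans)
Conditions: BnSH (3 equiv), BF3·OEt2 (0.2 equiv), CH2Cl2, −78 → −40 °C
Reagents that add atoms: phenylmethanethiol, SCc1ccccc1
Why: Lewis‑acid‑mediated SN1 exchange at C4 in which the thiol captures the cation trans to O3, giving a thioether that hard Lewis acids leave alone but a thiophilic silver salt can ionise later (orthogonal activation).

**Step 5**
Reactants: 5 4β‑(2‑ethoxyethoxy)‑penta‑O‑benzylepicatechin (1 equiv); 6 4β‑(benzylthio)‑penta‑O‑benzylepicatechin (3 equiv)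
Product: 7 penta‑O‑benzylepicatechin‑(4β→8)‑[4β‑(benzylthio)‑penta‑O‑benzylepicatechin] (A–B dimer thioether)
Conditions: Me3SiOTf (0.1 equiv), CH2Cl2, −78 °C; Et3N quench
Reagents that add atoms: none
Why: Friedel–Crafts‑type interflavan coupling in which Me3SiOTf ionises only the 4‑alkoxy donor 5 and C8 of the excess nucleophile 6, the most nucleophilic ring‑A position, should attack trans to the 3‑benzyloxy group to set the 4β→8 bond while the benzylthio group survives.

**Step 6**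
Reactants: 8 1,3,5‑trifluorobenzene
Product: 10 1,3‑bis(benzyloxy)‑5‑fluorobenzene, via 1‑(benzyloxy)‑3,5‑difluorobenzene 9 (not isolated)
Conditions: BnOH (2.1 equiv), NaH (2.2 equiv), NMP, 0 → 80 °C
Reagents that add atoms: benzyl alcohol, OCc1ccccc1
Why: Two successive SNAr displacements by benzyloxide on the electron‑poor arene, where each alkoxy group introduced slows the next substitution, so the reaction should stop at the monofluoride with this stoichiometry.

**Step 7**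
Reactants: 11 (R)‑4‑benzyloxazolidin‑2‑one; 12 (benzyloxy)acetyl chloride
Product: 14 (R)‑4‑benzyl‑3‑[(benzyloxy)acetyl]oxazolidin‑2‑one, via lithium oxazolidinide 13 (not isolated)
Conditions: n‑BuLi, THF, −78 °C; then 12, −78 → 0 °C
Reagents that add atoms: none
Why: N‑Acylation of the lithiated oxazolidinone with the acid chloride, the standard entry to an Evans glycolate imide.

**Step 8**
Reactants: 14 (R)‑4‑benzyl‑3‑[(benzyloxy)acetyl]oxazolidin‑2‑one; 15 3,4‑bis(benzyloxy)benzaldehyde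
Product: 18 (4R)‑4‑benzyl‑3‑[(2R,3S)‑2‑(benzyloxy)‑3‑[3,4‑bis(benzyloxy)phenyl]‑3‑hydroxypropanoyl]oxazolidin‑2‑one, via boron enolate 16 (not isolated), via boron aldolate 17 (not isolated)
Conditions: Bu2BOTf (1.2 equiv), Et3N (1.4 equiv), CH2Cl2, −78 → 0 °C; then 15, −78 → 0 °C; KH2PO4/Na2HPO4 buffer (pH 7), MeOH, H2O2, 0 °C
Reagents that add atoms: none
Why: Evans syn aldol reaction in which the (Z)‑boron enolate reacts through a closed chair transition state on the face away from the auxiliary benzyl group, which should set the 2,3‑syn relationship and the absolute configuration (2R,3S) that become C3 and C2 of unit C.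

**Step 9**
Reactants: 18 aldol adduct
Product: 19 (2R,3S)‑2‑(benzyloxy)‑3‑[3,4‑bis(benzyloxy)phenyl]‑3‑hydroxy‑N‑methoxy‑N‑methylpropanamide
Conditions: MeNHOMe·HCl (3 equiv), AlMe3 (3 equiv), CH2Cl2, −20 → 0 °C
Reagents that add atoms: N,O‑dimethylhydroxylamine hydrochloride, CNOC.Cl
Why: Aluminium‑amide transamidation of the imide, assisted by the free β‑hydroxyl, should give the Weinreb amide without epimerisation and return the auxiliary.

**Step 10**
Reactants: 19 β‑hydroxy Weinreb amide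
Product: 20 (2R,3S)‑2‑(benzyloxy)‑3‑[3,4‑bis(benzyloxy)phenyl]‑3‑[(tert‑butyldimethylsilyl)oxy]‑N‑methoxy‑N‑methylpropanamide
Conditions: TBSOTf (1.3 equiv), 2,6‑lutidine, CH2Cl2, −78 → 0 °C
Reagents that add atoms: tert‑butyldimethylsilyl trifluoromethanesulfonate, CC(C)(C)[Si](C)(C)OS(=O)(=O)C(F)(F)F
Why: Silylation of the benzylic hydroxyl (the future O1) masks it through the organolithium, hydride and cation steps and keeps it distinguishable from the benzyl‑protected O3.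

**Step 11**
Reactants: 10 1,3‑bis(benzyloxy)‑5‑fluorobenzene (1.3 equiv); 20 silylated Weinreb amide
Product: 23 (2R,3S)‑2‑(benzyloxy)‑3‑[3,4‑bis(benzyloxy)phenyl]‑1‑[2,4‑bis(benzyloxy)‑6‑fluorophenyl]‑3‑[(tert‑butyldimethylsilyl)oxy]propan‑1‑one, via aryllithium 21 (not isolated), via lithium hemiaminal 22 (not isolated)
Conditions: n‑BuLi (1.25 equiv), THF, −78 °C, 1 h; then 20, −78 → −50 °C; aq NH4Cl
Reagents that add atoms: none
Why: Directed ortho‑lithiation at the C–H flanked by fluorine and benzyloxy (the kinetically most acidic site at −78 °C) followed by Weinreb ketone synthesis, in which the lithium chelate prevents over‑addition and the low temperature prevents loss of LiF to an aryne.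

**Step 12**
Reactants: 23 aryl ketone
Product: 24 (1S,2S,3S)‑2‑(benzyloxy)‑3‑[3,4‑bis(benzyloxy)phenyl]‑1‑[2,4‑bis(benzyloxy)‑6‑fluorophenyl]‑3‑[(tert‑butyldimethylsilyl)oxy]propan‑1‑ol (1,2‑anti, 2,3‑syn)
Conditions: Zn(BH4)2, Et2O, −30 → 0 °C
Reagents that add atoms: none
Why: Cram‑chelate‑controlled reduction in which zinc bridges the ketone oxygen and the α‑benzyloxy group and hydride arrives on the face opposite the CH(OTBS)Ar substituent, which should give the 1,2‑anti alcohol, the future C4 of unit C.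

**Step 13**
Reactants: 7 A–B dimer thioether (1 equiv); 24 open‑chain alcohol (1.5 equiv)
Product: 25 open‑chain trimer silyl ether (C4β of unit B of the dimer bonded to the carbinol oxygen of 24 in place of the benzylthio group)
Conditions: AgBF4 (2.5 equiv), 2,6‑di‑tert‑butyl‑4‑methylpyridine (3 equiv), CH2Cl2, −40 → 0 °C, dark
Reagents that add atoms: none
Why: Thiophilic activation in which AgBF4 removes benzylthiolate from C4 of unit B and the secondary alcohol should capture the cation trans to the 3‑benzyloxy group (4β), while the hindered pyridine takes up HBF4 so that neither ether is re‑ionised and the fluorine on ring A of 24 damps ionisation at its own carbinol carbon.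

**Step 14**
Reactants: 25 open‑chain trimer silyl ether
Product: 26 open‑chain trimer with free C2 hydroxyl in unit C
Conditions: Bu4NF, THF, 0 °C → rt
Reagents that add atoms: none
Why: Fluoride‑induced Si–O cleavage frees the C2 hydroxyl under non‑acidic conditions that both benzylic ether bonds of the bridge tolerate.

**Step 15**
Reactants: 26 open‑chain trimer with free C2 hydroxyl
Product: 28 pentadeca‑O‑benzyl derivative of the target (unit C closed, 2,3‑cis‑3,4‑cis), via potassium alkoxide 27 (not isolated)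
Conditions: KH (1.5 equiv), 18‑crown‑6, THF, 0 °C; then DMF, 60 °C
Reagents that add atoms: none
Why: The potassium alkoxide on C2 of unit C adds to the fluorine‑bearing carbon of ring A (ipso attack, Meisenheimer‑type transition state) and fluoride leaves, which forms the O1–C8a bond and the pyran ring of unit C. The closest known reaction type is the intramolecular SNAr etherification of 3‑(2‑fluoroaryl)propanols to chromans, which has been used to close the pyran ring of catechin‑type flavan‑3‑ols. The ring closes in the 6‑exo‑trig mode (O1, C2, C3, C4, C4a, C8a), and no other oxygen can compete because O3 is benzylated and the C4 oxygen is an ether. No stereocentre is formed or broken, since the C2–O bond is kept, so the 2,3‑syn/3,4‑anti triad of the open chain is carried with retention into the 2,3‑cis‑3,4‑cis flavan, a pattern that closures through a C2 cation would not deliver. The step needs chemoselectivity for one C–F bond and one alkoxide, which the substrate secures because it has a single fluoroarene, a single free hydroxyl and benzyloxy groups that are meta to the C–F carbon. Because this ring is closed last, the doubly activated flavan‑4‑yl ether of unit C arises only after all Lewis‑acid steps.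

**Step 16**
Reactants: 28 pentadeca‑O‑benzyl trimer
Product: 29 CNP0310719.1 (target)
Conditions: H2 (1 atm), Pd(OH)2/C, THF/MeOH/H2O, rt
Reagents that add atoms: none
Why: Hydrogenolysis should cleave the fifteen O–CH2Ph bonds (twelve aryl and three secondary alkyl benzyl ethers), while the ring C2–O bonds and the C4–O–C4 bridge, secondary benzylic ethers between ortho‑substituted rings, react much more slowly under neutral conditions and no stereocentre is touched.

**Compound list**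
1 | (−)‑epicatechin, (2R,3R) | Oc1cc(O)c2c(c1)O[C@H](c1ccc(O)c(O)c1)[C@H](O)C2 | starting material
2 | 5,7,3′,4′‑tetra‑O‑benzyl‑(−)‑epicatechin | C(c1ccccc1)Oc1cc(OCc3ccccc3)c2c(c1)O[C@H](c1ccc(OCc3ccccc3)c(OCc3ccccc3)c1)[C@H](O)C2 | intermediate
3 | sodium 3‑alkoxide of 2 | C(c1ccccc1)Oc1cc(OCc3ccccc3)c2c(c1)O[C@H](c1ccc(OCc3ccccc3)c(OCc3ccccc3)c1)[C@H]([O-])C2.[Na+] | intermediate
4 | 3,5,7,3′,4′‑penta‑O‑benzyl‑(−)‑epicatechin | C(c1ccccc1)Oc1cc(OCc3ccccc3)c2c(c1)O[C@H](c1ccc(OCc3ccccc3)c(OCc3ccccc3)c1)[C@H](OCc1ccccc1)C2 | intermediate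
5 | 4β‑(2‑ethoxyethoxy)‑3,5,7,3′,4′‑penta‑O‑benzyl‑(−)‑epicatechin | C(c1ccccc1)Oc1cc(OCc3ccccc3)c2c(c1)O[C@H](c1ccc(OCc3ccccc3)c(OCc3ccccc3)c1)[C@H](OCc1ccccc1)[C@H]2OCCOCC | intermediate
6 | 4β‑(benzylthio)‑3,5,7,3′,4′‑penta‑O‑benzyl‑(−)‑epicatechin | C(c1ccccc1)Oc1cc(OCc3ccccc3)c2c(c1)O[C@H](c1ccc(OCc3ccccc3)c(OCc3ccccc3)c1)[C@H](OCc1ccccc1)[C@H]2SCc1ccccc1 | intermediate
7 | penta‑O‑benzylepicatechin‑(4β→8)‑[4β‑(benzylthio)‑penta‑O‑benzylepicatechin] | C(c1ccccc1)Oc1cc(OCc3ccccc3)c2c(c1)O[C@H](c1ccc(OCc3ccccc3)c(OCc3ccccc3)c1)[C@H](OCc1ccccc1)[C@H]2c1c(OCc3ccccc3)cc(OCc3ccccc3)c2c1O[C@H](c1ccc(OCc3ccccc3)c(OCc3ccccc3)c1)[C@H](OCc1ccccc1)[C@H]2SCc1ccccc1 | intermediate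
8 | 1,3,5‑trifluorobenzene | Fc1cc(F)cc(F)c1 | starting material
9 | 1‑(benzyloxy)‑3,5‑difluorobenzene | Fc1cc(F)cc(OCc2ccccc2)c1 | intermediate
10 | 1,3‑bis(benzyloxy)‑5‑fluorobenzene | Fc1cc(OCc2ccccc2)cc(OCc2ccccc2)c1 | intermediate
11 | (R)‑4‑benzyloxazolidin‑2‑one | O=C1N[C@H](Cc2ccccc2)CO1 | starting material
12 | (benzyloxy)acetyl chloride | O=C(Cl)COCc1ccccc1 | starting material
13 | lithium salt of 11 | O=C1[N-][C@H](Cc2ccccc2)CO1.[Li+] | intermediate
14 | (R)‑4‑benzyl‑3‑[(benzyloxy)acetyl]oxazolidin‑2‑one | O=C(COCc1ccccc1)N1[C@H](Cc2ccccc2)COC1=O | intermediate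
15 | 3,4‑bis(benzyloxy)benzaldehyde | O=Cc1ccc(OCc2ccccc2)c(OCc2ccccc2)c1 | starting material
16 | (Z)‑dibutylboron enolate of 14 | CCCCB(CCCC)O/C(N1[C@H](Cc2ccccc2)COC1=O)=C\OCc1ccccc1 | intermediate
17 | dibutylboron aldolate of 18 | O=C([C@H](OCc1ccccc1)[C@@H](OB(CCCC)CCCC)c1ccc(OCc2ccccc2)c(OCc2ccccc2)c1)N1[C@H](Cc2ccccc2)COC1=O | intermediate
18 | (4R)‑4‑benzyl‑3‑[(2R,3S)‑2‑(benzyloxy)‑3‑[3,4‑bis(benzyloxy)phenyl]‑3‑hydroxypropanoyl]oxazolidin‑2‑one | O=C([C@H](OCc1ccccc1)[C@@H](O)c1ccc(OCc2ccccc2)c(OCc2ccccc2)c1)N1[C@H](Cc2ccccc2)COC1=O | intermediate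
19 | (2R,3S)‑2‑(benzyloxy)‑3‑[3,4‑bis(benzyloxy)phenyl]‑3‑hydroxy‑N‑methoxy‑N‑methylpropanamide | CON(C)C(=O)[C@H](OCc1ccccc1)[C@@H](O)c1ccc(OCc2ccccc2)c(OCc2ccccc2)c1 | intermediate
20 | (2R,3S)‑2‑(benzyloxy)‑3‑[3,4‑bis(benzyloxy)phenyl]‑3‑[(tert‑butyldimethylsilyl)oxy]‑N‑methoxy‑N‑methylpropanamide | CON(C)C(=O)[C@H](OCc1ccccc1)[C@@H](O[Si](C)(C)C(C)(C)C)c1ccc(OCc2ccccc2)c(OCc2ccccc2)c1 | intermediate
21 | 2,4‑bis(benzyloxy)‑6‑fluorophenyllithium | [Li]c1c(F)cc(OCc2ccccc2)cc1OCc1ccccc1 | intermediate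
22 | lithium hemiaminal (tetrahedral adduct of 21 and 20) | [Li+].[O-]C(N(C)OC)(c1c(F)cc(OCc2ccccc2)cc1OCc1ccccc1)[C@H](OCc1ccccc1)[C@@H](O[Si](C)(C)C(C)(C)C)c1ccc(OCc2ccccc2)c(OCc2ccccc2)c1 | intermediate
23 | (2R,3S)‑2‑(benzyloxy)‑3‑[3,4‑bis(benzyloxy)phenyl]‑1‑[2,4‑bis(benzyloxy)‑6‑fluorophenyl]‑3‑[(tert‑butyldimethylsilyl)oxy]propan‑1‑one | O=C(c1c(F)cc(OCc2ccccc2)cc1OCc1ccccc1)[C@H](OCc1ccccc1)[C@@H](O[Si](C)(C)C(C)(C)C)c1ccc(OCc2ccccc2)c(OCc2ccccc2)c1 | intermediate
24 | (1S,2S,3S)‑2‑(benzyloxy)‑3‑[3,4‑bis(benzyloxy)phenyl]‑1‑[2,4‑bis(benzyloxy)‑6‑fluorophenyl]‑3‑[(tert‑butyldimethylsilyl)oxy]propan‑1‑ol | O[C@@H](c1c(F)cc(OCc2ccccc2)cc1OCc1ccccc1)[C@H](OCc1ccccc1)[C@@H](O[Si](C)(C)C(C)(C)C)c1ccc(OCc2ccccc2)c(OCc2ccccc2)c1 | intermediate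
25 | open‑chain trimer silyl ether (dimer of 7 with SBn replaced by the carbinol oxygen of 24) | C(c1ccccc1)Oc1cc(OCc3ccccc3)c2c(c1)O[C@H](c1ccc(OCc3ccccc3)c(OCc3ccccc3)c1)[C@H](OCc1ccccc1)[C@H]2c1c(OCc3ccccc3)cc(OCc3ccccc3)c2c1O[C@H](c1ccc(OCc3ccccc3)c(OCc3ccccc3)c1)[C@H](OCc1ccccc1)[C@H]2O[C@@H](c1c(F)cc(OCc3ccccc3)cc1OCc1ccccc1)[C@H](OCc1ccccc1)[C@@H](O[Si](C)(C)C(C)(C)C)c1ccc(OCc3ccccc3)c(OCc3ccccc3)c1 | intermediate
26 | open‑chain trimer with free C2 hydroxyl in unit C | C(c1ccccc1)Oc1cc(OCc3ccccc3)c2c(c1)O[C@H](c1ccc(OCc3ccccc3)c(OCc3ccccc3)c1)[C@H](OCc1ccccc1)[C@H]2c1c(OCc3ccccc3)cc(OCc3ccccc3)c2c1O[C@H](c1ccc(OCc3ccccc3)c(OCc3ccccc3)c1)[C@H](OCc1ccccc1)[C@H]2O[C@@H](c1c(F)cc(OCc3ccccc3)cc1OCc1ccccc1)[C@H](OCc1ccccc1)[C@@H](O)c1ccc(OCc3ccccc3)c(OCc3ccccc3)c1 | intermediate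
27 | potassium C2‑alkoxide of 26 | C(c1ccccc1)Oc1cc(OCc3ccccc3)c2c(c1)O[C@H](c1ccc(OCc3ccccc3)c(OCc3ccccc3)c1)[C@H](OCc1ccccc1)[C@H]2c1c(OCc3ccccc3)cc(OCc3ccccc3)c2c1O[C@H](c1ccc(OCc3ccccc3)c(OCc3ccccc3)c1)[C@H](OCc1ccccc1)[C@H]2O[C@@H](c1c(F)cc(OCc3ccccc3)cc1OCc1ccccc1)[C@H](OCc1ccccc1)[C@@H]([O-])c1ccc(OCc3ccccc3)c(OCc3ccccc3)c1.[K+] | intermediate
28 | pentadeca‑O‑benzyl derivative of the target | C(c1ccccc1)Oc1cc(OCc3ccccc3)c2c(c1)O[C@H](c1ccc(OCc3ccccc3)c(OCc3ccccc3)c1)[C@H](OCc1ccccc1)[C@H]2c1c(OCc3ccccc3)cc(OCc3ccccc3)c2c1O[C@H](c1ccc(OCc3ccccc3)c(OCc3ccccc3)c1)[C@H](OCc1ccccc1)[C@H]2O[C@H]1c2c(OCc3ccccc3)cc(OCc3ccccc3)cc2O[C@@H](c2ccc(OCc3ccccc3)c(OCc3ccccc3)c2)[C@H]1OCc1ccccc1 | intermediate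
29 | CNP0310719.1 | Oc1cc(O)c2c(c1)O[C@H](c1ccc(O)c(O)c1)[C@H](O)[C@H]2c1c(O)cc(O)c2c1O[C@H](c1ccc(O)c(O)c1)[C@H](O)[C@H]2O[C@H]1c2c(O)cc(O)cc2O[C@@H](c2ccc(O)c(O)c2)[C@H]1O | target

**Totals**
Total step count: 16. Longest linear sequence: 10 steps (steps 7 to 16).

**Steps most likely to fail**

Step 13. The hindered secondary alcohol may lose the competition for the C4 cation to ring‑A carbons of a second dimer molecule, which would give C‑linked oligomers. The fallback caps the most nucleophilic free position. Setting out from 5, bromination with NBS in CH2Cl2 at −20 °C should give the 8‑bromo donor F1. Coupling of F1 with 6 under the conditions of step 5 should give the 8‑bromo dimer thioether F2. Etherification of F2 with 24 under the conditions of step 13 should give the 8‑bromo open‑chain trimer F3, which has no free C8 in unit A. Bromine–lithium exchange (n‑BuLi, THF, −78 °C) to the aryllithium F4 and a methanol quench should return 25, where the route is rejoined.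

Step 15. The crowded trimer may close sluggishly, and long heating with base may degrade it. The fallback closes the ring on the monomer and joins the halves afterwards. From 24, Bu4NF in THF should give the diol F5. KH (2.2 equiv) in DMF at 80 °C should form the dipotassium dialkoxide F6, of which only the C2 alkoxide can reach the C–F carbon, since the C4 alkoxide would have to close a four‑membered ring. This should give the potassium salt F7 and, after aqueous work‑up, the all‑cis flavan‑4‑ol F8. Etherification of 7 with F8 under the buffered conditions of step 13 should then give 28 directly.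

Step 16. Hydrogenolysis may not stop at the O–CH2Ph bonds, and slow cleavage of the two benzylic C4–O bonds would cut the molecule at the ether bridge. The fallback replaces surface hydrogenolysis by single‑electron reduction. From 28, excess lithium 4,4′‑di‑tert‑butylbiphenylide (LiDBB) in THF at −78 °C should cleave the benzyl ethers by dissociative electron transfer into the unsubstituted phenyl rings. The first cleavages turn the flavan rings into phenoxides that resist further electron uptake, which should shield the ring C2–O bonds and the bridge. This should give the pentadecalithium salt of the target F9, and a quench with deoxygenated aq NH4Cl at −78 °C should give 29.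

**Further compounds**
F1 | step 13 | 8‑bromo‑4β‑(2‑ethoxyethoxy)‑3,5,7,3′,4′‑penta‑O‑benzyl‑(−)‑epicatechin | C(c1ccccc1)Oc1cc(OCc3ccccc3)c2c(c1Br)O[C@H](c1ccc(OCc3ccccc3)c(OCc3ccccc3)c1)[C@H](OCc1ccccc1)[C@H]2OCCOCC
F2 | step 13 | 8‑bromo analogue of 7 (bromine on C8 of unit A) | C(c1ccccc1)Oc1cc(OCc3ccccc3)c2c(c1Br)O[C@H](c1ccc(OCc3ccccc3)c(OCc3ccccc3)c1)[C@H](OCc1ccccc1)[C@H]2c1c(OCc3ccccc3)cc(OCc3ccccc3)c2c1O[C@H](c1ccc(OCc3ccccc3)c(OCc3ccccc3)c1)[C@H](OCc1ccccc1)[C@H]2SCc1ccccc1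
F3 | step 13 | 8‑bromo analogue of 25 | C(c1ccccc1)Oc1cc(OCc3ccccc3)c2c(c1Br)O[C@H](c1ccc(OCc3ccccc3)c(OCc3ccccc3)c1)[C@H](OCc1ccccc1)[C@H]2c1c(OCc3ccccc3)cc(OCc3ccccc3)c2c1O[C@H](c1ccc(OCc3ccccc3)c(OCc3ccccc3)c1)[C@H](OCc1ccccc1)[C@H]2O[C@@H](c1c(F)cc(OCc3ccccc3)cc1OCc1ccccc1)[C@H](OCc1ccccc1)[C@@H](O[Si](C)(C)C(C)(C)C)c1ccc(OCc3ccccc3)c(OCc3ccccc3)c1
F4 | step 13 | 8‑lithio analogue of 25 | C(c1ccccc1)Oc1cc(OCc3ccccc3)c2c(c1[Li])O[C@H](c1ccc(OCc3ccccc3)c(OCc3ccccc3)c1)[C@H](OCc1ccccc1)[C@H]2c1c(OCc3ccccc3)cc(OCc3ccccc3)c2c1O[C@H](c1ccc(OCc3ccccc3)c(OCc3ccccc3)c1)[C@H](OCc1ccccc1)[C@H]2O[C@@H](c1c(F)cc(OCc3ccccc3)cc1OCc1ccccc1)[C@H](OCc1ccccc1)[C@@H](O[Si](C)(C)C(C)(C)C)c1ccc(OCc3ccccc3)c(OCc3ccccc3)c1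
F5 | step 15 | (1S,2R,3S)‑2‑(benzyloxy)‑3‑[3,4‑bis(benzyloxy)phenyl]‑1‑[2,4‑bis(benzyloxy)‑6‑fluorophenyl]propane‑1,3‑diol | O[C@@H](c1c(F)cc(OCc2ccccc2)cc1OCc1ccccc1)[C@H](OCc1ccccc1)[C@@H](O)c1ccc(OCc2ccccc2)c(OCc2ccccc2)c1
F6 | step 15 | dipotassium dialkoxide of F5 | [K+].[K+].[O-][C@@H](c1c(F)cc(OCc2ccccc2)cc1OCc1ccccc1)[C@H](OCc1ccccc1)[C@@H]([O-])c1ccc(OCc2ccccc2)c(OCc2ccccc2)c1
F7 | step 15 | potassium 4‑alkoxide of F8 | [K+].[O-][C@H]1c2c(OCc3ccccc3)cc(OCc3ccccc3)cc2O[C@@H](c2ccc(OCc3ccccc3)c(OCc3ccccc3)c2)[C@H]1OCc1ccccc1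
F8 | step 15 | all‑cis (2S series) 3,5,7‑tris(benzyloxy)‑2‑[3,4‑bis(benzyloxy)phenyl]chroman‑4‑ol | O[C@H]1c2c(OCc3ccccc3)cc(OCc3ccccc3)cc2O[C@@H](c2ccc(OCc3ccccc3)c(OCc3ccccc3)c2)[C@H]1OCc1ccccc1
F9 | step 16 | pentadecalithium salt of 29 | [O-]c1cc([O-])c2c(c1)O[C@H](c1ccc([O-])c([O-])c1)[C@H]([O-])[C@H]2c1c([O-])cc([O-])c2c1O[C@H](c1ccc([O-])c([O-])c1)[C@H]([O-])[C@H]2O[C@H]1c2c([O-])cc([O-])cc2O[C@@H](c2ccc([O-])c([O-])c2)[C@H]1[O-].[Li+].[Li+].[Li+].[Li+].[Li+].[Li+].[Li+].[Li+].[Li+].[Li+].[Li+].[Li+].[Li+].[Li+].[Li+]
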